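**Retrosynthetic overview**

1. The plan rests on C6 (core numbering: C1 isobutyryl bridgehead, C2 CMe2, C3 CH‑prenyl, C4 CH2, C5 prenyl bridgehead, C7/C8 ketones). C6 is a tertiary carbinol bearing the C7 ketone and the exocyclic acyl carbon, and it lies β to the C8 ketone through C5. It is therefore the aldol adduct of a C5 enolate with the middle carbonyl of an α,β‑diketo ester chain on C1; the C5–C6 bond closes the cyclopentane C1–C7–C6–C5–C8 onto the cyclohexanone C1–C2–C3–C4–C5–C8.
2. Target ⇐ (Z)‑selective semihydrogenation of the C6 ynone ⇐ Pd/Cu coupling of the C6 thioester with 2‑methylbut‑3‑yn‑2‑ol ⇐ C6 methyl ester of the aldol product.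
3. Tricarbonyl ⇐ periodinane oxidation of a β‑keto ester ⇐ hydration of a C1 alkynoate, then C5 prenylation. The C1 quaternary centre ⇐ enolate addition–elimination on methyl 3‑bromopropiolate, trans to the C3 prenyl group.
4. β‑Diketone ⇐ two cuprate additions and an isobutyraldehyde aldol on (S)‑4‑prenylcyclohexenone ⇐ enamine‑catalysed Michael addition of 5‑methylhex‑4‑enal to methyl vinyl ketone, which sets C3 and with it the absolute configuration.
5. Ring order: cyclohexane ring first (step 3), cyclopentane ring second (step 13).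

Key step: step 13

**Route**

Step 1
Reactants: 1 methyl 5-methylhex-4-enoate
Product: 2 5-methylhex-4-enal
Conditions: i-Bu2AlH (1.05 equiv), CH2Cl2, −78 °C; aq. potassium sodium tartrate
Reagents that add atoms: none
Why: Partial ester reduction: the aluminium hemiacetal formed by one hydride transfer is stable at −78 °C and gives the aldehyde on hydrolysis.

Step 2
Reactants: 2 5-methylhex-4-enal; 3 but-3-en-2-one
Product: 4 (2S)-5-methyl-2-(3-oxobutyl)hex-4-enal
Conditions: (S)-2-[methoxy(diphenyl)methyl]pyrrolidine (5 mol %), ethyl 3,4-dihydroxybenzoate (20 mol %), neat, 4 °C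
Reagents that add atoms: none
Why: Enamine-catalysed Michael addition in which the E-enamine of 2 is attacked by the enone on the face away from the diphenyl(methoxy)methyl group of the (S)-catalyst, setting the future C3 centre.

Step 3
Reactants: 4 (2S)-5-methyl-2-(3-oxobutyl)hex-4-enal
Product: 5 (4S)-4-(3-methylbut-2-en-1-yl)cyclohex-2-en-1-one
Conditions: 0.1 M KOH (aq), n-Bu4NOH (cat.), Et2O–THF, reflux
Reagents that add atoms: none
Why: Intramolecular aldol condensation of the methyl ketone enolate onto the aldehyde closes the six-membered enone; the existing centre becomes the γ-carbon and is not involved in the ring closure.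

Step 4
Reactants: 5 (4S)-4-(3-methylbut-2-en-1-yl)cyclohex-2-en-1-one
Product: 6 trimethyl{[(3S,4S)-3-methyl-4-(3-methylbut-2-en-1-yl)cyclohex-1-en-1-yl]oxy}silane
Conditions: Me2CuLi (from MeLi, CuI), Me3SiCl, Et3N, THF–Et2O, −78 °C
Reagents that add atoms: lithium dimethylcuprate, [Li+].C[Cu-]C; chlorotrimethylsilane, C[Si](C)(C)Cl
Why: Silyl-chloride-accelerated conjugate addition of the Gilman cuprate anti to the C4 substituent with O-silylation of the enolate; the new methyl-bearing centre is transient.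

Step 5
Reactants: 6 trimethyl{[(3S,4S)-3-methyl-4-(3-methylbut-2-en-1-yl)cyclohex-1-en-1-yl]oxy}silane
Product: 7 (4S)-3-methyl-4-(3-methylbut-2-en-1-yl)cyclohex-2-en-1-one
Conditions: Pd(OAc)2 (10 mol %), O2 (1 atm), DMSO, rt
Reagents that add atoms: none
Why: Saegusa–Ito oxidation: divalent palladium palladates the silyl enol ether and β-hydride elimination from the methyl-bearing carbon re-forms the enone, now β-methylated, under neutral conditions that leave C4 and the prenyl olefin untouched.

Step 6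
Reactants: 7 (4S)-3-methyl-4-(3-methylbut-2-en-1-yl)cyclohex-2-en-1-one; 8 2-methylpropanal
Product: 10 (4S)-2-(1-hydroxy-2-methylpropyl)-3,3-dimethyl-4-(3-methylbut-2-en-1-yl)cyclohexan-1-one, via lithium enolate 9 (not isolated)
Conditions: Me2CuLi (from MeLi, CuI), Et2O, −20 → 0 °C; ZnCl2, then 8, −78 °C; aq. NH4Cl
Reagents that add atoms: lithium dimethylcuprate, [Li+].C[Cu-]C (methyl in 10, lithium in 9)
Why: A second cuprate conjugate addition builds the gem-dimethyl carbon (no new stereocentre) and delivers the enolate regiospecifically at the adjacent carbon, which is trapped as its zinc enolate in an aldol addition; the two uncontrolled new centres are removed in step 7.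

Step 7
Reactants: 10 (4S)-2-(1-hydroxy-2-methylpropyl)-3,3-dimethyl-4-(3-methylbut-2-en-1-yl)cyclohexan-1-one
Product: 11 (4S)-3,3-dimethyl-4-(3-methylbut-2-en-1-yl)-2-(2-methylpropanoyl)cyclohexan-1-one
Conditions: Dess–Martin periodinane, CH2Cl2, 0 °C → rt
Reagents that add atoms: none
Why: Dess–Martin oxidation of the secondary alcohol gives the β-diketone; the trisubstituted olefin is inert to the periodinane.

Step 8
Reactants: 12 methyl prop-2-ynoate
Product: 13 methyl 3-bromoprop-2-ynoate
Conditions: NBS, AgNO3 (10 mol %), acetone, rt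
Reagents that add atoms: N-bromosuccinimide, O=C1CCC(=O)N1Br
Why: Silver-catalysed electrophilic bromination of the terminal alkyne C–H through the silver acetylide.

Step 9
Reactants: 11 (4S)-3,3-dimethyl-4-(3-methylbut-2-en-1-yl)-2-(2-methylpropanoyl)cyclohexan-1-one; 13 methyl 3-bromoprop-2-ynoate
Product: 14 methyl 3-[(1S,3S)-2,2-dimethyl-3-(3-methylbut-2-en-1-yl)-1-(2-methylpropanoyl)-6-oxocyclohexyl]prop-2-ynoate
Conditions: Cs2CO3, n-Bu4NBr (10 mol %), toluene, −20 → 0 °C
Reagents that add atoms: none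
Why: Nucleophilic acetylenic substitution (conjugate addition–elimination) of the ammonium β-diketonate at the bromine-bearing sp carbon, a small soft electrophile that reacts at carbon where an acyl chloride would O-acylate; attack is axial, anti to the pseudoaxial C2 methyl and trans to the C3 prenyl group, which sets the C1 quaternary centre while C5 is still unsubstituted and cannot bias the face.

Step 10
Reactants: 14 methyl 3-[(1S,3S)-2,2-dimethyl-3-(3-methylbut-2-en-1-yl)-1-(2-methylpropanoyl)-6-oxocyclohexyl]prop-2-ynoate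
Product: 16 methyl 3-[(1R,3S)-2,2-dimethyl-3-(3-methylbut-2-en-1-yl)-1-(2-methylpropanoyl)-6-oxocyclohexyl]-3-oxopropanoate, via enamino ester 15 (not isolated)
Conditions: morpholine (1.1 equiv), THF, 0 °C; then 1 M HCl (aq), rt
Reagents that add atoms: morpholine, C1COCCN1 (in 15); water, O (in 16)
Why: Amine conjugate addition to the ynoate at the carbon β to the ester and acid hydrolysis of the β-enamino ester amount to an ester-directed hydration that places the ketone on C7; no stereocentre is formed.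

Step 11
Reactants: 16 methyl 3-[(1R,3S)-2,2-dimethyl-3-(3-methylbut-2-en-1-yl)-1-(2-methylpropanoyl)-6-oxocyclohexyl]-3-oxopropanoate; 17 1-bromo-3-methylbut-2-ene
Product: 19 methyl 3-[(1R,3R,5RS)-2,2-dimethyl-3,5-bis(3-methylbut-2-en-1-yl)-1-(2-methylpropanoyl)-6-oxocyclohexyl]-3-oxopropanoate, via dilithium dienolate 18 (not isolated)
Conditions: LiN(i-Pr)2 (2.2 equiv), THF, −78 °C; 17 (1.05 equiv), −78 → −40 °C; aq. NH4Cl
Reagents that add atoms: lithium diisopropylamide, CC(C)N([Li])C(C)C (lithium in 18)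
Why: Dianion alkylation: the first equivalent of base stores the chain as its unreactive β-keto ester enolate, the second removes a C5 hydrogen (the only accessible α-CH2), and the more basic ketone enolate is alkylated by the allylic bromide; C5 forms as a mixture that is erased by enolisation in step 13.

Step 12
Reactants: 19 methyl 3-[(1R,3R,5RS)-2,2-dimethyl-3,5-bis(3-methylbut-2-en-1-yl)-1-(2-methylpropanoyl)-6-oxocyclohexyl]-3-oxopropanoate
Product: 20 methyl 3-[(1R,3R,5RS)-2,2-dimethyl-3,5-bis(3-methylbut-2-en-1-yl)-1-(2-methylpropanoyl)-6-oxocyclohexyl]-2,3-dioxopropanoate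
Conditions: Dess–Martin periodinane (3 equiv), pyridine, CH2Cl2, rt; toluene azeotrope
Reagents that add atoms: Dess–Martin periodinane, CC(=O)OI1(OC(C)=O)(OC(C)=O)OC(=O)c2ccccc12 (oxygen of the new C6 carbonyl)
Why: Periodinane oxidation of the enolised β-keto ester methylene, by α-oxygenation followed by alcohol oxidation, gives the vicinal tricarbonyl; unlike dioxirane, ozone or singlet oxygen, the periodinane leaves the two prenyl olefins alone.

Step 13
Reactants: 20 methyl 3-[(1R,3R,5RS)-2,2-dimethyl-3,5-bis(3-methylbut-2-en-1-yl)-1-(2-methylpropanoyl)-6-oxocyclohexyl]-2,3-dioxopropanoate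
Product: 21 methyl (1R,3R,5S,6R)-6-hydroxy-2,2-dimethyl-3,5-bis(3-methylbut-2-en-1-yl)-1-(2-methylpropanoyl)-7,8-dioxobicyclo[3.2.1]octane-6-carboxylate
Conditions: DBU (0.2 equiv), 4 Å molecular sieves, CH2Cl2, −40 → 0 °C; then AcOH
Reagents that add atoms: none
Why: DBU reversibly removes the C5 hydrogen, the only α-hydrogen of the C8 ketone (the isobutyryl methine belongs to a tert-alkyl isopropyl ketone whose enolate is disfavoured by allylic strain), and the enolate adds to the central, most electrophilic carbonyl of the α,β-diketo ester on C1, an intramolecular aldol addition to a vicinal tricarbonyl. The cyclopentane C1–C7–C6–C5–C8 closes 5-exo-trig at C6 with the C5=C8 enolate bond inside the new ring (5-enolendo); this is geometrically possible because the chain stands 1,3-diaxial to the C5 p-orbital of the chair enolate, whereas attack at C7 or at the ester carbon would need a four- or six-membered ring. C5 can bond only on the face that carries the C1 chain, so its configuration follows from C1, set in step 9 trans to the equatorial C3 prenyl group that holds the chain axial. At C6 the metal-free amidinium enolate should react through an open transition state with the C6 oxygen turned away from the enolate oxygen (endo) and the ester in the less encumbered exo position, syn to C8 and not eclipsing C4; reversibility of the addition under DBU should favour the same epimer. The step needs chemoselectivity for aldol addition over ene reaction of the prenyl groups and over retro-Claisen cleavage at C1, which low temperature, exclusion of water and a catalytic non-nucleophilic base are meant to secure.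

Step 14
Reactants: 21 methyl (1R,3R,5S,6R)-6-hydroxy-2,2-dimethyl-3,5-bis(3-methylbut-2-en-1-yl)-1-(2-methylpropanoyl)-7,8-dioxobicyclo[3.2.1]octane-6-carboxylate
Product: 22 S-ethyl (1R,3R,5S,6R)-6-hydroxy-2,2-dimethyl-3,5-bis(3-methylbut-2-en-1-yl)-1-(2-methylpropanoyl)-7,8-dioxobicyclo[3.2.1]octane-6-carbothioate
Conditions: Me2AlSEt (from AlMe3, EtSH; 3 equiv), CH2Cl2, 0 °C → rt
Reagents that add atoms: ethanethiol, CCS (delivered as Me2AlSEt)
Why: Aluminium thiolate conversion of an ester into a thioester, in which the C6 alkoxide binds aluminium and delivers the thiolate to the neighbouring ester carbonyl, while the three ketones, each next to a quaternary carbon, do not add the soft nucleophile irreversibly; no stereocentre changes.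

Step 15
Reactants: 22 S-ethyl (1R,3R,5S,6R)-6-hydroxy-2,2-dimethyl-3,5-bis(3-methylbut-2-en-1-yl)-1-(2-methylpropanoyl)-7,8-dioxobicyclo[3.2.1]octane-6-carbothioate; 23 2-methylbut-3-yn-2-ol
Product: 24 (1R,3R,5S,6S)-6-hydroxy-6-(4-hydroxy-4-methylpent-2-ynoyl)-2,2-dimethyl-3,5-bis(3-methylbut-2-en-1-yl)-1-(2-methylpropanoyl)bicyclo[3.2.1]octane-7,8-dione
Conditions: PdCl2(dppf) (10 mol %), P(2-furyl)3 (25 mol %), CuI (1.7 equiv), Et3N–DMF, 50 °C
Reagents that add atoms: none
Why: Sonogashira-type acyl alkynylation of a thioester: zerovalent palladium inserts into the C–S bond, the copper acetylide of 23 transmetalates and reductive elimination gives the ynone, with CuI taking up the thiolate; ketones and both tertiary alcohols are spectators.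

Step 16
Reactants: 24 (1R,3R,5S,6S)-6-hydroxy-6-(4-hydroxy-4-methylpent-2-ynoyl)-2,2-dimethyl-3,5-bis(3-methylbut-2-en-1-yl)-1-(2-methylpropanoyl)bicyclo[3.2.1]octane-7,8-dione
Product: 25 (1R,3R,5S,6S)-6-hydroxy-6-[(2Z)-4-hydroxy-4-methylpent-2-enoyl]-2,2-dimethyl-3,5-bis(3-methylbut-2-en-1-yl)-1-(2-methylpropanoyl)bicyclo[3.2.1]octane-7,8-dione
Conditions: H2 (1 atm), Pd/CaCO3 poisoned with Pb(OAc)2, quinoline, EtOAc, 0 °C
Reagents that add atoms: none
Why: Lindlar semihydrogenation delivers both hydrogens syn on the poisoned palladium surface and gives the (Z)-enone; the trisubstituted prenyl olefins are not reduced and the tertiary γ-alcohol cannot dehydrate to a furan.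

**Compound list**

1 | methyl 5-methylhex-4-enoate | COC(=O)CCC=C(C)C | starting material
2 | 5-methylhex-4-enal | O=CCCC=C(C)C | intermediate
3 | but-3-en-2-one | CC(=O)C=C | starting material
4 | (2S)-5-methyl-2-(3-oxobutyl)hex-4-enal | O=C[C@H](CC=C(C)C)CCC(C)=O | intermediate
5 | (4S)-4-(3-methylbut-2-en-1-yl)cyclohex-2-en-1-one | O=C1C=C[C@H](CC=C(C)C)CC1 | intermediate
6 | trimethyl{[(3S,4S)-3-methyl-4-(3-methylbut-2-en-1-yl)cyclohex-1-en-1-yl]oxy}silane | C[Si](C)(C)OC1=C[C@@H](C)[C@H](CC=C(C)C)CC1 | intermediate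
7 | (4S)-3-methyl-4-(3-methylbut-2-en-1-yl)cyclohex-2-en-1-one | O=C1C=C(C)[C@H](CC=C(C)C)CC1 | intermediate
8 | 2-methylpropanal | CC(C)C=O | starting material
9 | lithium (4S)-3,3-dimethyl-4-(3-methylbut-2-en-1-yl)cyclohex-1-en-1-olate | [Li]OC1=CC(C)(C)[C@H](CC=C(C)C)CC1 | intermediate
10 | (4S)-2-(1-hydroxy-2-methylpropyl)-3,3-dimethyl-4-(3-methylbut-2-en-1-yl)cyclohexan-1-one (epimers at C2 and at the carbinol) | CC(C)=CC[C@@H]1CCC(=O)C(C(O)C(C)C)C1(C)C | intermediate
11 | (4S)-3,3-dimethyl-4-(3-methylbut-2-en-1-yl)-2-(2-methylpropanoyl)cyclohexan-1-one (C2 epimers and enol) | CC(C)=CC[C@@H]1CCC(=O)C(C(=O)C(C)C)C1(C)C | intermediate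
12 | methyl prop-2-ynoate | COC(=O)C#C | starting material
13 | methyl 3-bromoprop-2-ynoate | COC(=O)C#CBr | intermediate
14 | methyl 3-[(1S,3S)-2,2-dimethyl-3-(3-methylbut-2-en-1-yl)-1-(2-methylpropanoyl)-6-oxocyclohexyl]prop-2-ynoate | CC(C)=CC[C@@H]1CCC(=O)[C@@](C(=O)C(C)C)(C#CC(=O)OC)C1(C)C | intermediate
15 | methyl 3-[(1S,3S)-2,2-dimethyl-3-(3-methylbut-2-en-1-yl)-1-(2-methylpropanoyl)-6-oxocyclohexyl]-3-(morpholin-4-yl)prop-2-enoate (alkene geometry not defined) | CC(C)=CC[C@@H]1CCC(=O)[C@@](C(=O)C(C)C)(C(=CC(=O)OC)N2CCOCC2)C1(C)C | intermediate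
16 | methyl 3-[(1R,3S)-2,2-dimethyl-3-(3-methylbut-2-en-1-yl)-1-(2-methylpropanoyl)-6-oxocyclohexyl]-3-oxopropanoate | CC(C)=CC[C@@H]1CCC(=O)[C@@](C(=O)C(C)C)(C(=O)CC(=O)OC)C1(C)C | intermediate
17 | 1-bromo-3-methylbut-2-ene | CC(C)=CCBr | starting material
18 | dilithium dienolate of 16 (C5=C8 ketone enolate and chain β-keto ester enolate) | CC(C)=CC[C@@H]1CC=C(O[Li])[C@@](C(=O)C(C)C)(C(O[Li])=CC(=O)OC)C1(C)C | intermediate
19 | methyl 3-[(1R,3R,5RS)-2,2-dimethyl-3,5-bis(3-methylbut-2-en-1-yl)-1-(2-methylpropanoyl)-6-oxocyclohexyl]-3-oxopropanoate | CC(C)=CC[C@@H]1CC(CC=C(C)C)C(=O)[C@@](C(=O)C(C)C)(C(=O)CC(=O)OC)C1(C)C | intermediate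
20 | methyl 3-[(1R,3R,5RS)-2,2-dimethyl-3,5-bis(3-methylbut-2-en-1-yl)-1-(2-methylpropanoyl)-6-oxocyclohexyl]-2,3-dioxopropanoate | CC(C)=CC[C@@H]1CC(CC=C(C)C)C(=O)[C@@](C(=O)C(C)C)(C(=O)C(=O)C(=O)OC)C1(C)C | intermediate
21 | methyl (1R,3R,5S,6R)-6-hydroxy-2,2-dimethyl-3,5-bis(3-methylbut-2-en-1-yl)-1-(2-methylpropanoyl)-7,8-dioxobicyclo[3.2.1]octane-6-carboxylate (hydroxyl endo, ester exo) | CC(C)=CC[C@@H]1C[C@]2(CC=C(C)C)C(=O)[C@@](C(=O)C(C)C)(C(=O)[C@@]2(O)C(=O)OC)C1(C)C | intermediate
22 | S-ethyl (1R,3R,5S,6R)-6-hydroxy-2,2-dimethyl-3,5-bis(3-methylbut-2-en-1-yl)-1-(2-methylpropanoyl)-7,8-dioxobicyclo[3.2.1]octane-6-carbothioate | CC(C)=CC[C@@H]1C[C@]2(CC=C(C)C)C(=O)[C@@](C(=O)C(C)C)(C(=O)[C@@]2(O)C(=O)SCC)C1(C)C | intermediate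
23 | 2-methylbut-3-yn-2-ol | CC(C)(O)C#C | starting material
24 | (1R,3R,5S,6S)-6-hydroxy-6-(4-hydroxy-4-methylpent-2-ynoyl)-2,2-dimethyl-3,5-bis(3-methylbut-2-en-1-yl)-1-(2-methylpropanoyl)bicyclo[3.2.1]octane-7,8-dione | CC(C)=CC[C@@H]1C[C@]2(CC=C(C)C)C(=O)[C@@](C(=O)C(C)C)(C(=O)[C@@]2(O)C(=O)C#CC(C)(C)O)C1(C)C | intermediate
25 | (1R,3R,5S,6S)-6-hydroxy-6-[(2Z)-4-hydroxy-4-methylpent-2-enoyl]-2,2-dimethyl-3,5-bis(3-methylbut-2-en-1-yl)-1-(2-methylpropanoyl)bicyclo[3.2.1]octane-7,8-dione | CC(C)=CC[C@@H]1C[C@]2(CC=C(C)C)C(=O)[C@@](C(=O)C(C)C)(C(=O)[C@@]2(O)C(=O)/C=C\C(C)(C)O)C1(C)C | target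

**Step count**

Total: 16 steps. Longest linear sequence: 15 steps (steps 1–7 and 9–16); step 8 prepares the alkynylating agent.

**Steps most likely to fail**

1. Step 13 (key step). The amidine may add to a ketone of the triacyl C1 centre and start a retro-Claisen fragmentation, or the closure may run through an ion-paired array in which the C6 oxygen faces the enolate oxygen, which would erode facial selectivity at C6. The fallback sets out from 20 and avoids a free enolate. Me3SiOTf and Et3N in CH2Cl2 at −78 → −20 °C should convert the C8 ketone in the flask into the C5=C8 trimethylsilyl enol ether of 20 F2. This adds in a Mukaiyama aldol, through an open transition state with the two silyloxy groups apart, to the silyl-activated central carbonyl and gives the C6 O-trimethylsilyl ether of 21 F3. HF·pyridine in MeCN at 0 °C then removes the silyl group and the route is rejoined at 21.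

2. Step 9. The enolate may attack bromine instead of carbon (halogen transfer, which returns 11 on work-up), or it may fail to reach the sp carbon next to the gem-dimethyl group. The fallback sets out from 11. Ethynyl transfer from hypervalent iodine, using 1-[(trimethylsilyl)ethynyl]-1,2-benziodoxol-3(1H)-one and n-Bu4NF in THF at −78 °C, offers no halogen to abstract and should give (2R,4S)-2-ethynyl-3,3-dimethyl-4-(3-methylbut-2-en-1-yl)-2-(2-methylpropanoyl)cyclohexan-1-one F1. Oxidative methoxycarbonylation of the terminal alkyne (PdCl2 cat., CuCl2, NaOAc, CO, MeOH, rt) then rejoins the route at 14.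

3. Step 14. The C6 aluminium alkoxide may open by retro-aldol reaction with loss of the C6 configuration, or acyl substitution at the neopentyl ester may not take place. The fallback sets out from 19 and moves the exchange ahead of the ring closure. Me2AlSEt in CH2Cl2 at 0 °C → rt acts on the unhindered CH2CO2Me group and should give S-ethyl 3-[(1R,3R,5RS)-2,2-dimethyl-3,5-bis(3-methylbut-2-en-1-yl)-1-(2-methylpropanoyl)-6-oxocyclohexyl]-3-oxopropanethioate F4. Dess–Martin periodinane and pyridine, as in step 12, give the α,β-diketo thioester S-ethyl 3-[(1R,3R,5RS)-2,2-dimethyl-3,5-bis(3-methylbut-2-en-1-yl)-1-(2-methylpropanoyl)-6-oxocyclohexyl]-2,3-dioxopropanethioate F5. DBU, as in step 13, closes F5 directly to 22, where the route is rejoined.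

**Further compounds**

F1 | step 9 | (2R,4S)-2-ethynyl-3,3-dimethyl-4-(3-methylbut-2-en-1-yl)-2-(2-methylpropanoyl)cyclohexan-1-one | CC(C)=CC[C@@H]1CCC(=O)[C@@](C(=O)C(C)C)(C#C)C1(C)C
F2 | step 13 | methyl 3-[(1S,3R)-2,2-dimethyl-3,5-bis(3-methylbut-2-en-1-yl)-1-(2-methylpropanoyl)-6-(trimethylsilyloxy)cyclohex-5-en-1-yl]-2,3-dioxopropanoate (C5=C8 trimethylsilyl enol ether of 20) | CC(C)=CC[C@@H]1CC(CC=C(C)C)=C(O[Si](C)(C)C)[C@@](C(=O)C(C)C)(C(=O)C(=O)C(=O)OC)C1(C)C
F3 | step 13 | methyl (1R,3R,5S,6R)-2,2-dimethyl-3,5-bis(3-methylbut-2-en-1-yl)-1-(2-methylpropanoyl)-7,8-dioxo-6-(trimethylsilyloxy)bicyclo[3.2.1]octane-6-carboxylate (C6 O-trimethylsilyl ether of 21) | CC(C)=CC[C@@H]1C[C@]2(CC=C(C)C)C(=O)[C@@](C(=O)C(C)C)(C(=O)[C@@]2(O[Si](C)(C)C)C(=O)OC)C1(C)C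
F4 | step 14 | S-ethyl 3-[(1R,3R,5RS)-2,2-dimethyl-3,5-bis(3-methylbut-2-en-1-yl)-1-(2-methylpropanoyl)-6-oxocyclohexyl]-3-oxopropanethioate | CC(C)=CC[C@@H]1CC(CC=C(C)C)C(=O)[C@@](C(=O)C(C)C)(C(=O)CC(=O)SCC)C1(C)C
F5 | step 14 | S-ethyl 3-[(1R,3R,5RS)-2,2-dimethyl-3,5-bis(3-methylbut-2-en-1-yl)-1-(2-methylpropanoyl)-6-oxocyclohexyl]-2,3-dioxopropanethioate | CC(C)=CC[C@@H]1CC(CC=C(C)C)C(=O)[C@@](C(=O)C(C)C)(C(=O)C(=O)C(=O)SCC)C1(C)C
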